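## Retrosynthetic overview

1. Target 16 ⇐ one global hydrogenolysis (two N–O bonds, one O–benzyl bond) of the bis(1-silyloxyindole) 15.
2. Both pyrrole rings of 15 ⇐ two aryl C–N bonds (N1–C7a of each indole), closed together in one flask from the bis(nitroalkane) 11; each nitro nitrogen becomes an indole nitrogen.
3. 11 ⇐ two C–C bonds: sequential Br–Li exchange on dibromide 2, with conjugate addition to nitrostyrene 6 and then nitrostyrene 5.
4. 2 ⇐ 1,2,4,5-tetramethoxybenzene 1; 5 ⇐ 3-(benzyloxy)benzaldehyde 3 + nitromethane 4.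
5. Ring order: the three benzene rings are bought; the two pyrrole rings are formed last, both at once.

Assumption: the target has no stereocentre and no configurationally fixed axis, so the achiral compound as drawn is the single species to be made; 1, 3, 4 and 6 are taken as catalogue chemicals.

## Route

Step 1
Reactants: 1 1,2,4,5-tetramethoxybenzene
Product: 2 1,4-dibromo-2,3,5,6-tetramethoxybenzene
Conditions: NBS (2.2 equiv), MeCN, 0 °C to 40 °C
Reagents that add atoms: N-bromosuccinimide, O=C1CCC(=O)N1Br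
Why: Electrophilic aromatic bromination; the only two C–H positions are each flanked by two methoxy groups, so double substitution can give only this isomer.

Step 2
Reactants: 3 3-(benzyloxy)benzaldehyde; 4 nitromethane
Product: 5 (E)-1-(benzyloxy)-3-(2-nitrovinyl)benzene
Conditions: 4 (5 equiv), NH4OAc (0.5 equiv), AcOH, 100 °C
Reagents that add atoms: none
Why: Henry (nitroaldol) condensation with dehydration under ammonium acetate catalysis gives the conjugated nitroalkene as the thermodynamically favoured E isomer.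

Step 3
Reactants: 2 1,4-dibromo-2,3,5,6-tetramethoxybenzene; 6 (E)-1-methoxy-4-(2-nitrovinyl)benzene; 5 (E)-1-(benzyloxy)-3-(2-nitrovinyl)benzene
Product: 11 1-{1-[3-(benzyloxy)phenyl]-2-nitroethyl}-2,3,5,6-tetramethoxy-4-[1-(4-methoxyphenyl)-2-nitroethyl]benzene, via aryllithium 7 (not isolated), via bromoaryl lithium nitronate 8 (not isolated), via lithioaryl lithium nitronate 9 (not isolated), via dilithium bis(nitronate) 10 (not isolated)
Conditions: t-BuLi (2.0 equiv), THF/Et2O, –78 °C; 6 (1.0 equiv), –78 °C; cool to –100 °C, t-BuLi (2.1 equiv); 5 (1.05 equiv), –100 to –78 °C; AcOH (excess), –78 °C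
Reagents that add atoms: none
Why: Bromine–lithium exchange followed by Michael addition of the aryllithium to the β-nitrostyrene, run twice in one flask; the first adduct rests as a charge-protected lithium nitronate while the second Br–Li exchange (faster at –100 °C than any addition to a nitronate) takes place, and the two benzylic stereocentres form without control (diastereomer mixture) and are both erased in step 4.

Step 4
Reactants: 11 1-{1-[3-(benzyloxy)phenyl]-2-nitroethyl}-2,3,5,6-tetramethoxy-4-[1-(4-methoxyphenyl)-2-nitroethyl]benzene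
Product: 15 5-(benzyloxy)-1-[(tert-butyldimethylsilyl)oxy]-3-{4-[1-[(tert-butyldimethylsilyl)oxy]-6-methoxy-1H-indol-3-yl]-2,3,5,6-tetramethoxyphenyl}-1H-indole, via bis(N,N-disilyloxyenamine) 12 (not isolated), via bis(nitrosoalkene) 13 (not isolated), via bis(1-hydroxyindole) 14 (not isolated)
Conditions: TBSOTf (7 equiv), Et3N (8 equiv), ClCH2CH2Cl, –20 °C to rt, then 60 °C
Reagents that add atoms: tert-butyldimethylsilyl trifluoromethanesulfonate, CC(C)(C)[Si](C)(C)OS(=O)(=O)C(F)(F)F
Why: Proposed new method: a twofold silylative dehydration and aryl C–N ring closure of a β,β-diaryl primary nitroalkane, in which double O-silylation with β-deprotonation gives the N,N-bis(silyloxy)enamine 12, silyl-triflate-promoted loss of disiloxane unmasks the conjugated nitrosoalkene 13 whose β-carbon is fully substituted and so closed to the usual nucleophile capture, and the electrophilic nitroso nitrogen therefore closes onto the ortho C–H carbon of the coplanar outer aryl ring (1,5-electrocyclisation, then a re-aromatising hydrogen shift to the 1-hydroxyindole 14, capped in the flask as its silyl ether), the hexasubstituted central ring offering no ortho C–H and closure on the benzyloxyphenyl ring going para to oxygen (less hindered, more electron-rich carbon) to fix the 5-oxygenation; the closest known reaction types are the double silylation of nitroalkanes to N,N-bis(silyloxy)enamines with Lewis-acid release of nitrosoalkenes, and the nitrosoalkene-to-N-hydroxyindole closure accepted for CO/palladium reductive cyclisations of β-nitrostyrenes (Cadogan–Sundberg manifold); no stereocentre is formed.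

Step 5
Reactants: 15 5-(benzyloxy)-1-[(tert-butyldimethylsilyl)oxy]-3-{4-[1-[(tert-butyldimethylsilyl)oxy]-6-methoxy-1H-indol-3-yl]-2,3,5,6-tetramethoxyphenyl}-1H-indole
Product: 16 3-[2,3,5,6-tetramethoxy-4-(6-methoxy-1H-indol-3-yl)phenyl]-1H-indol-5-ol
Conditions: H2 (1 atm), 10% Pd/C, THF/MeOH, rt
Reagents that add atoms: none
Why: Catalytic hydrogenolysis cleaves the two weak indole N–O bonds (as for 1-alkoxy- and 1-hydroxyindoles) and the benzyl ether in one operation, while aryl methyl ethers and the indole rings are untouched at 1 atm and room temperature; no stereocentre is involved.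

## Compound list

1 | 1,2,4,5-tetramethoxybenzene | COc1cc(OC)c(OC)cc1OC | starting material
2 | 1,4-dibromo-2,3,5,6-tetramethoxybenzene | COc1c(Br)c(OC)c(OC)c(Br)c1OC | intermediate
3 | 3-(benzyloxy)benzaldehyde | O=Cc1cccc(OCc2ccccc2)c1 | starting material
4 | nitromethane | C[N+](=O)[O-] | starting material
5 | (E)-1-(benzyloxy)-3-(2-nitrovinyl)benzene | [O-][N+](=O)/C=C/c1cccc(OCc2ccccc2)c1 | intermediate
6 | (E)-1-methoxy-4-(2-nitrovinyl)benzene | COc1ccc(/C=C/[N+](=O)[O-])cc1 | starting material
7 | (4-bromo-2,3,5,6-tetramethoxyphenyl)lithium (not isolated) | [Li]c1c(OC)c(OC)c(Br)c(OC)c1OC | intermediate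
8 | lithium nitronate of 1-bromo-2,3,5,6-tetramethoxy-4-[1-(4-methoxyphenyl)-2-nitroethyl]benzene (not isolated) | COc1ccc(cc1)C(C=[N+]([O-])[O-])c1c(OC)c(OC)c(Br)c(OC)c1OC.[Li+] | intermediate
9 | lithium nitronate of {2,3,5,6-tetramethoxy-4-[1-(4-methoxyphenyl)-2-nitroethyl]phenyl}lithium (not isolated) | COc1ccc(cc1)C(C=[N+]([O-])[O-])c1c(OC)c(OC)c([Li])c(OC)c1OC.[Li+] | intermediate
10 | dilithium bis(nitronate) of 11 (not isolated) | COc1ccc(cc1)C(C=[N+]([O-])[O-])c1c(OC)c(OC)c(C(C=[N+]([O-])[O-])c2cccc(OCc3ccccc3)c2)c(OC)c1OC.[Li+].[Li+] | intermediate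
11 | 1-{1-[3-(benzyloxy)phenyl]-2-nitroethyl}-2,3,5,6-tetramethoxy-4-[1-(4-methoxyphenyl)-2-nitroethyl]benzene (mixture of diastereomers) | COc1ccc(cc1)C(C[N+](=O)[O-])c1c(OC)c(OC)c(C(C[N+](=O)[O-])c2cccc(OCc3ccccc3)c2)c(OC)c1OC | intermediate
12 | bis(N,N-disilyloxyenamine): each CH–CH2NO2 arm of 11 converted to C=CH–N(OTBS)2 (E/Z mixture, not isolated) | COc1ccc(cc1)C(=CN(O[Si](C)(C)C(C)(C)C)O[Si](C)(C)C(C)(C)C)c1c(OC)c(OC)c(C(=CN(O[Si](C)(C)C(C)(C)C)O[Si](C)(C)C(C)(C)C)c2cccc(OCc3ccccc3)c2)c(OC)c1OC | intermediate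
13 | bis(nitrosoalkene): 1-{1-[3-(benzyloxy)phenyl]-2-nitrosoethenyl}-2,3,5,6-tetramethoxy-4-[1-(4-methoxyphenyl)-2-nitrosoethenyl]benzene (not isolated) | COc1ccc(cc1)C(=CN=O)c1c(OC)c(OC)c(C(=CN=O)c2cccc(OCc3ccccc3)c2)c(OC)c1OC | intermediate
14 | 5-(benzyloxy)-3-[4-(1-hydroxy-6-methoxy-1H-indol-3-yl)-2,3,5,6-tetramethoxyphenyl]-1H-indol-1-ol (not isolated) | COc1ccc2c(c1)n(O)cc2-c1c(OC)c(OC)c(-c2cn(O)c3ccc(OCc4ccccc4)cc23)c(OC)c1OC | intermediate
15 | 5-(benzyloxy)-1-[(tert-butyldimethylsilyl)oxy]-3-{4-[1-[(tert-butyldimethylsilyl)oxy]-6-methoxy-1H-indol-3-yl]-2,3,5,6-tetramethoxyphenyl}-1H-indole | COc1ccc2c(c1)n(O[Si](C)(C)C(C)(C)C)cc2-c1c(OC)c(OC)c(-c2cn(O[Si](C)(C)C(C)(C)C)c3ccc(OCc4ccccc4)cc23)c(OC)c1OC | intermediate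
16 | 3-[2,3,5,6-tetramethoxy-4-(6-methoxy-1H-indol-3-yl)phenyl]-1H-indol-5-ol | COc1ccc2c(-c3c(OC)c(OC)c(-c4c[nH]c5ccc(O)cc45)c(OC)c3OC)c[nH]c2c1 | target

## Step count and risks

Total steps: 5. Longest linear sequence: 4 (1 → 2 → 11 → 15 → 16; the branch 3 → 5 → 11 → 15 → 16 is equally long).

**Step 4 (the proposed new step).** Three things can go wrong. The silanolate or triflate may return to the diaryl carbon and give an α-silyloxy oxime ether, the usual fate of bis(silyloxy)enamines. The nitrosoalkene may close through oxygen to a 1,2-benzoxazine. The benzyloxyphenyl ring may close partly at the crowded ortho carbon and give some 7-benzyloxy isomer.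

Fallback with known chemistry, setting out from 11 and coming back at 16: both nitroalkyl groups of 11 are deprotonated (LDA, THF, –78 °C) and trapped with PhSeBr to give the bis(α-phenylselanyl nitroalkane) F4. Oxidation with H2O2 (CH2Cl2, 0 °C to rt) and selenoxide syn-elimination gives the bis(2,2-diaryl-1-nitroethene) F5. The established reductive cyclisation of β,β-diaryl nitroalkenes under CO (1 atm) with Pd(OAc)2 and 1,10-phenanthroline in DMF at 110 °C then closes the same two N–C7a bonds and gives the N–H bis-indole benzyl ether F6. Hydrogenolysis of F6 (H2, 10% Pd/C) gives 16.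

**Step 3.** The second Br–Li exchange is run in the presence of a lithium nitronate; t-BuLi may attack or deprotonate the nitronate, or the nitronate may add to the second nitrostyrene.

Fallback setting out from 2 and coming back at 11: 2 is converted with t-BuLi (4.2 equiv, THF, –78 °C) into 1,4-dilithio-2,3,5,6-tetramethoxybenzene F1, so that no alkyllithium ever meets a nitronate. A 1:1 mixture of 5 and 6 is added and the mixture is quenched with AcOH. Chromatography separates 11 (statistical ceiling 50%) from the symmetrical bis(4-methoxyphenyl) adduct F2 and the symmetrical bis(3-benzyloxyphenyl) adduct F3.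

**Step 5.** The bulky N–O–silyl bonds may resist hydrogenolysis, the electron-rich rings may over-reduce on forcing, and the 5-hydroxyindole product is air-sensitive.

Fallback setting out from 15 and coming back at 16, replacing the single hydrogenolysis by stepwise chemical cleavage: TBAF (THF, 0 °C) removes both silyl groups to give the bis(1-hydroxyindole) 14, here isolated. Zn dust in AcOH reduces both N–O bonds to give the N–H bis-indole benzyl ether F7 (the same structure as F6). BCl3 with pentamethylbenzene (CH2Cl2, –78 °C) then removes the benzyl group without touching the methyl ethers and gives 16.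

## Further compounds

F1 | step 3 | 1,4-dilithio-2,3,5,6-tetramethoxybenzene | [Li]c1c(OC)c(OC)c([Li])c(OC)c1OC
F2 | step 3 | 2,3,5,6-tetramethoxy-1,4-bis[1-(4-methoxyphenyl)-2-nitroethyl]benzene | COc1ccc(cc1)C(C[N+](=O)[O-])c1c(OC)c(OC)c(C(C[N+](=O)[O-])c2ccc(OC)cc2)c(OC)c1OC
F3 | step 3 | 1,4-bis{1-[3-(benzyloxy)phenyl]-2-nitroethyl}-2,3,5,6-tetramethoxybenzene | [O-][N+](=O)CC(c1cccc(OCc2ccccc2)c1)c1c(OC)c(OC)c(C(C[N+](=O)[O-])c2cccc(OCc3ccccc3)c2)c(OC)c1OC
F4 | step 4 | 1-{1-[3-(benzyloxy)phenyl]-2-nitro-2-(phenylselanyl)ethyl}-2,3,5,6-tetramethoxy-4-[1-(4-methoxyphenyl)-2-nitro-2-(phenylselanyl)ethyl]benzene | COc1ccc(cc1)C(C([Se]c2ccccc2)[N+](=O)[O-])c1c(OC)c(OC)c(C(C([Se]c2ccccc2)[N+](=O)[O-])c2cccc(OCc3ccccc3)c2)c(OC)c1OC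
F5 | step 4 | 1-{1-[3-(benzyloxy)phenyl]-2-nitroethenyl}-2,3,5,6-tetramethoxy-4-[1-(4-methoxyphenyl)-2-nitroethenyl]benzene | COc1ccc(cc1)C(=C[N+](=O)[O-])c1c(OC)c(OC)c(C(=C[N+](=O)[O-])c2cccc(OCc3ccccc3)c2)c(OC)c1OC
F6 | step 4 | 5-(benzyloxy)-3-[2,3,5,6-tetramethoxy-4-(6-methoxy-1H-indol-3-yl)phenyl]-1H-indole | COc1ccc2c(c1)[nH]cc2-c1c(OC)c(OC)c(-c2c[nH]c3ccc(OCc4ccccc4)cc23)c(OC)c1OC
F7 | step 5 | 5-(benzyloxy)-3-[2,3,5,6-tetramethoxy-4-(6-methoxy-1H-indol-3-yl)phenyl]-1H-indole | COc1ccc2c(c1)[nH]cc2-c1c(OC)c(OC)c(-c2c[nH]c3ccc(OCc4ccccc4)cc23)c(OC)c1OC
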